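The earlier runs and the new flask were generated by integration with constants of no real substance.

Free catalyst in this flask serves two cycles that draw on one reagent. It binds starting material to catalyst intermediate A, which reagent turns into target and free catalyst. It also binds second substrate to catalyst intermediate B, which reagent turns into second product and free catalyst. Target can go on with starting material to side product, or with reagent to over-reaction product.

| flask | starting material | second substrate | reagent | free catalyst | remark | time |
|---|---|---|---|---|---|---|
| ochre | 0.20 M | 1 equiv | 1.5 equiv | 1.6 mol% | run made earlier |  |
| green | 0.20 M | 1 equiv | 1.5 equiv | 5.1 mol% | run made earlier |  |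
| gamma | 0.20 M | 1.00 equiv | 1.50 equiv | 2 mol% |  | 4.0 h |
| delta | 0.20 M | 1.00 equiv | 1.50 equiv | 6 mol% |  | 4.0 h |

| run | time / min | target / % |
|---|---|---|
| ochre | 25.0 | 4 |
| ochre | 50.0 | 10 |
| ochre | 80.0 | 11 |
| ochre | 90.0 | 12 |
| ochre | 120 | 12 |
| green | 10.0 | 7 |
| green | 20.0 | 16 |
| green | 30.0 | 21 |
| green | 60.0 | 26 |
| green | 120 | 23 |

(readings scatter by 2 percentage points)

1. which of the two there is more of at the end, counted by the starting material in each, gamma (side product / target)
2. which of the two there is more of at the end, counted by the starting material in each, delta (side product / target)
3. how much target is there at the end, in percent of the starting material charged: gamma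
4. how much target is there at the end, in percent of the starting material charged: delta

First the main step by itself. Target fraction over catalyst fraction over time counts turnovers into target per minute, here at the second reading of each run:

ochre: 0.125 min⁻¹; green: 0.157 min⁻¹; mean: 0.141 min⁻¹

At that pace gamma reaches 67.6% of the charge in 4.0 h, while delta's 203% exceeds the charge.

Now add the loss of target. Both runs level off, which I read as making and loss in balance. The level does not follow catalyst in proportion: 3.19 times the catalyst gives 2.17 times the level, as read. So I carry the power of catalyst read from these two levels, 0.667, to the new loadings:

gamma, from ochre: 13.9%; delta, from green: 29.0%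

Last comes the second cycle. Each turnover of either cycle spends one reagent, and over-reaction product takes reagent too, so the charge pays for a count no larger than the turnover budget, reagent equivalents over catalyst fraction. I assume the second cycle keeps the pace of the first, which doubles the clock:

budget: gamma 75.0; delta 25.0; turnovers in the time: 67.6

Gamma's budget lasts, so my gamma stays near its level. Delta's is smaller, which makes reagent the limiting reagent, spent at about 88.7 min. Target then only falls. On the same clock, green's budget of 29.4 ends between its last two readings, and those give a fall, with wide scatter, of 0.00204 min⁻¹. My delta is therefore:

21.3%

The forecast gives side product ahead in both flasks, with target at 14% (10% to 18%) in gamma and 27% (19% to 33%) in delta, which is above my delta. Its ground: “Delta should be near 27%, with starting material exhausted.”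

Side product leads in both flasks, with 50.9% in gamma and 59.7% in delta. Target stands at 10.7% in gamma and 18.2% in delta.

    reagent + catalyst intermediate B → free catalyst + second product (k = 462 M⁻¹ h⁻¹)
    starting material + free catalyst ⇌ catalyst intermediate A (K = 11.0 M⁻¹, k = 344 M⁻¹ h⁻¹)
    second substrate + free catalyst ⇌ catalyst intermediate B (K = 10.0 M⁻¹, k = 203 M⁻¹ h⁻¹)
    reagent + catalyst intermediate A → free catalyst + target (k = 106 M⁻¹ h⁻¹)
    starting material + target → side product (k = 5.69 M⁻¹ h⁻¹)
    reagent + target → over-reaction product (k = 1.88 M⁻¹ h⁻¹)

Delta, with a budget of 25.0, ends with 0.520% of its reagent charge but 12.7% of its starting material. Its neighbour with 0.900 equiv of reagent has a budget of 15.0 and ends with 0.0416% of its reagent and target at 4.32%. Gamma has drawn reagent worth 62.9 of its 75.0 turnovers and is still moving: at 40.0 h its reagent stands at 0% and its target at 0.228%. Delta is not at rest either: by 40.0 h its side product reaches 85.6% and its target falls to 5.34%.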